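Readings and results stem from a simulated flask on assumed constants.

A leftover is where I start: in dawn, summer and dusk the reagent is charged at 1.05 equiv, so the starting material is the limiting reagent, and the surplus, the reagent charged beyond the starting material, is 5.00 % of the starting material charged.

| flask | starting material | reagent | remark | time |
|---|---|---|---|---|
| south-east | 0.020 M | 0.70 equiv (in portions, 4) | run made earlier; portions every 50 min |  |
| west | 0.020 M | 0.53 equiv (in portions, 4) | run made earlier; portions every 50 min |  |
| dawn | 0.020 M | 1.05 equiv (in portions, 4) | the portions of reagent follow each other after 50 min, the first at the start | 10 h |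
| summer | 0.040 M | 1.05 equiv (in portions, 4) | the portions of reagent follow each other after 50 min, the first at the start | 10 h |
| dusk | 0.080 M | 1.05 equiv (in portions, 4) | the portions of reagent follow each other after 50 min, the first at the start | 10 h |

| run | time / h | intermediate / % | target / % |
|---|---|---|---|
| south-east | 0.500 | 0 | 2 |
| south-east | 1.50 | 2 | 6 |
| south-east | 3.00 | 2 | 20 |
| south-east | 4.00 | 0 | 23 |
| south-east | 6.00 | 0 | 33 |
| west | 0.500 | 0 | 2 |
| west | 1.50 | 0 | 6 |
| west | 3.00 | 0 | 13 |
| west | 4.00 | 0 | 20 |
| west | 6.00 | 2 | 25 |

(readings scatter by 1.5 percentage points)

- what was read earlier has a scatter of 1.5 percentage points, one standard deviation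
- "hardly changes" means that all values lie within two and a half points (for a concentration: within two and a half percent of the largest)

- [intermediate] at the end for dawn, summer, dusk, in this order
- the course of these numbers from the first flask to the last (rises, then falls / rises all the way / hardly changes / falls all the way / falls, then rises)

In south-east and west the reagent is the smaller charge, and at 6.00 h the target stands at 47.1 % and 47.2 % of the reagent charged, so as a reading the target follows the reagent. No reading of the intermediate in those runs exceeds 2 %, close to the scatter of 1.5 percentage points, so I take it as a steady state, its level following the product of starting material and reagent present.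

The asked number therefore needs both leftovers, and the surplus links them: if a starting material leaves by meeting a reagent and in no other way, reagent left minus starting material left equals the surplus. So my reckoning expects a row that rises and flattens. But neither run shows the starting material, so this balance is untested.

The forecast gives 4.000 × 10⁻⁵ M, 7.000 × 10⁻⁵ M and 1.000 × 10⁻⁴ M, a course that rises all the way, with “the intermediate at steady state”.

The flasks give 4.63 × 10⁻⁵ M, 6.07 × 10⁻⁵ M and 5.54 × 10⁻⁵ M, a course that rises, then falls, turning at a starting concentration of 0.050 M.

starting material + reagent → intermediate (k = 0.00290 M⁻¹ s⁻¹); intermediate → target (k = 0.00300 s⁻¹); starting material + target → side product (k = 4.40 × 10⁻⁴ M⁻¹ s⁻¹) At the end of dusk, the reagent left is 21.9 % of the starting material charged and the starting material left is 4.0 %, so their gap exceeds the surplus by 12.9 %. In dawn, the same subtraction gives 5.36 %. The side product counts as two in its percentage, so by units it stands at 12.9 % of the starting material charged in dusk and 5.36 % in dawn.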